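## The problem

Target 36 is a 2,3-dihydrobenzofuran whose benzene ring A has no free position. It carries oxygen at C4, C6 and C7a and carbon at C3a, C5 (isobutyryl) and C7 (a methylene bridge to C3' of the 4-hydroxy-2-pyrone ring C). Ring B (O1, C2, C3) holds the only stereocentre, C2 (R), which bears the isopropenyl group. Nothing else in the molecule can relay or correct it, so it has to come from the chiral pool or a catalyst and then stay untouched. The fragile parts are the allylic aryl ether at C2 (acid opens it or expands ring B to a chroman, and the alkene adds HX), the hydroxypyrone (a vinylogous acid and a lactone), and the methylene bridge between two electron-rich rings. A classical route must tell C5 from C7 and O1 from the two phenolic oxygens on a phloroglucinol. The structure offers a way around this: oxygen and carbon substituents alternate around ring A, which is the pattern a 3-oxygenated vinylketene (C3a, C4, C5, C6) and an alkynyl ether (C7, C7a) give on benzannulation. The three atoms O1–C2–C3 join the alkyne oxygen to the ketene α-carbon, so ring B can be the tether that makes the annulation intramolecular and is closed by it.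

## Retrosynthesis

**36 ⇒ 33.** The isopropenyl double bond is made last, by dehydration of tertiary carbinol 33 through triacetates 34 and 35. An alkene at this position could not be carried earlier: an allyl alkynyl ether would rearrange, and the alkene would not survive Lewis-acid acylation. The forward reaction must eliminate towards a methyl group and not towards C2–H, with the acidic hydroxyls masked.

**33 ⇒ 30 + 31.** The C5–acyl bond is cut next, leading through benzyl ether 32 to resorcinol 30 and isobutyryl chloride 31. C5 is the only unsubstituted carbon of 30, so the acylation needs no regiocontrol. Introducing the ketone after the organolithium chemistry avoids protecting it. The benzyl ether is removed by neutral hydrogenolysis while no alkene is present.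

**30 ⇒ 29 ⇒ 24 (key disconnection).** Bonds C6–C7, C3a–C7a and C5–C6 are cut, which removes rings A and B together. Cuts at O1–C7a or C3–C3a would leave ring A to be assembled and differentiated by substitution chemistry. The chosen cut places every ring A substituent by construction and uses the C2 stereocentre only as a bystander. Precursor 24 is a monocyclic cyclobutenone carrying an alkynyl ether on a three-atom tether. The forward reaction must open the cyclobutenone without heat, add ketene to alkyne in one orientation, and aromatize.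

**24 ⇒ 21 + 10.** The propargylic C–C bond and the silyl enol ether are cut. Two constraints fix the order of events. Ketene cannot tell two alkynyl ethers apart, and a cyclobutenone cannot survive the alkynyllithium. The four-membered ring is therefore built while only one ynol ether exists and is then carried as its vinylogous acid 21. The lithium salt of 21 is inert to n-BuLi, and O-silylation at the end regenerates the cyclobutenone. The silyl group on the future C4 oxygen later comes off with fluoride.

**21 ⇒ 20 ⇒ 19 ⇒ 17.** Ketene adds to the ethoxyalkyne of 19 and supplies C5 and C6. The 1,2-dichlorovinyl ether is the latent alkynyl ether (C7a, C7) and does not react with ketene. It is made from alcohol 17 and trichloroethylene.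

**17 ⇒ 14 + 15; 14 ⇒ 13 ⇒ 11.** The C3–C(sp) bond comes from opening epoxide 14 with lithium ethoxyacetylide 16 (from 15). The stereocentre is bought with methyl (R)-glycidate 11. The tertiary oxygen is benzylated, not silylated, because a silyl group would migrate to the neighbouring alkoxide in the trichloroethylene step.

**10 ⇒ 9 ⇒ 8 ⇒ 7 ⇒ 5 ⇒ 4 ⇒ 1 + 2.** The pyrone is made by γ-acylation of the dianion 3 of keto ester 1 and lactonization. Chloroformylation sets the C3' carbon and activates C4' for exchange to a fluoride-labile 2-(trimethylsilyl)ethyl ether. Reduction and bromination give electrophile 10.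

## Roads not taken

**Alternative 1:** Cut O1–C2 and C3–C3a. Iodophenol A1 and isoprene A2 would combine at zerovalent palladium with a chiral ligand (Larock-type heteroannulation): carbopalladation, then phenoxide attack on the π-allyl complex, to give A3.
- Merits: C2 and the isopropenyl group arrive in one step, no masked carbinol and no dehydration are needed, and the racemic reaction class is well established. This road is clearly shorter than the chosen one.
- Weak points: A1 is flanked on both sides and very electron-rich, so oxidative addition is slow. Enantiocontrol in attack on the π-allyl intermediate is the uncertain part, and regiochemistry of diene insertion must also hold. A3 still needs the bridge to the pyrone at C7 and removal of acetal groups by acid next to the allylic ether.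
- Comparison: the chosen plan takes C2 from the chiral pool with certainty and fixes the C5/C7 pattern by construction. It pays for this with about twice the step count.

**Alternative 2:** Cut C3'–C4' and O1'–C2', so ring C is built last. The acylketene from dioxinone A4 would add to silyl ketene acetal A5, and collapse of the orthoester would expel the C6 phenoxide to give A6.
- Merits: the pyrone is formed directly on the finished core, and no bridge-forming coupling is needed.
- Weak points: A5 must be made by enolizing a lactone next to an enolizable aryl ketone. The cycloaddition needs heat with the isopropenyl ether present. The orthoester can collapse in two directions. The road does not address rings A and B or C2 at all.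
- Comparison: it is complementary rather than competing and is more convergent at the end. The chosen plan attaches a ready-made pyrone by simple alkylation and uses its key step to solve ring A.

**Alternative 3:** Cut C2–C3. The sodium salt of tosylhydrazone A7 would give an aryl diazomethane, and a chiral dirhodium tetracarboxylate would insert the carbene into one enantiotopic O–CH2 hydrogen to give A8.
- Merits: the stereocentre is set catalytically on a complete arene, and no chiral starting material is needed.
- Weak points: the carbene has no acceptor group and sits between two ortho substituents. The C–H bond is next to a quaternary carbon. Ylide formation at the ether oxygen, azine formation and dimerization compete, and enantioselectivity is unproven. Bridge and dehydration remain to be done.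
- Comparison: it is shorter to ring B. The chosen plan has certainty at C2 and unambiguous placement of all six ring A substituents.

Key step: step 14

Remark: locants C2–C7a are those of the dihydrobenzofuran of 36 and primed locants those of the pyrone. Compound 21 is written as the enol of the cyclobutane-1,3-dione. It is assumed that the chloroformylation known for 4-hydroxycoumarin carries over to pyrone 5.

## Route

Step 1
Reactants: 1 methyl 3-oxopentanoate; 2 N-methoxy-N-methylpropanamide
Product: 4 methyl 4-methyl-3,5-dioxoheptanoate, via dilithium dianion 3 (not isolated)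
Conditions: LiN(iPr)2 (2.1 equiv), THF, −78 → 0 °C; then 2, −78 → 0 °C; aq. HCl
Reagents that add atoms: none
Why: Dianion γ-acylation of a β-keto ester: the second deprotonation makes the γ-carbon the most nucleophilic site, and the Weinreb amide acylates it without over-addition.

Step 2
Reactants: 4 methyl 4-methyl-3,5-dioxoheptanoate
Product: 5 6-ethyl-4-hydroxy-5-methyl-2H-pyran-2-one
Conditions: DBU (1.2 equiv), toluene, 110 °C; aq. HCl
Reagents that add atoms: none
Why: Base-mediated lactonization of a 3,5-dioxo ester (enol oxygen onto the ester), the standard entry to 4-hydroxy-2-pyrones; the base is stoichiometric because the product is acidic.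

Step 3
Reactants: 5 6-ethyl-4-hydroxy-5-methyl-2H-pyran-2-one
Product: 7 4-chloro-6-ethyl-5-methyl-2-oxo-2H-pyran-3-carbaldehyde, via iminium chloride 6 (not isolated)
Conditions: POCl3, DMF, 0 → 60 °C; then aq. NaOAc
Reagents that add atoms: N,N-dimethylformamide, CN(C)C=O; phosphoryl chloride, O=P(Cl)(Cl)Cl; water, O
Why: Vilsmeier–Haack chloroformylation: C3' is the nucleophilic carbon of the vinylogous acid and the only free ring position, and the 4-hydroxyl becomes chloride as in the coumarin series.

Step 4
Reactants: 7 4-chloro-6-ethyl-5-methyl-2-oxo-2H-pyran-3-carbaldehyde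
Product: 8 6-ethyl-5-methyl-2-oxo-4-[2-(trimethylsilyl)ethoxy]-2H-pyran-3-carbaldehyde
Conditions: Me3SiCH2CH2OH, Et3N, CH2Cl2, 0 °C → rt
Reagents that add atoms: 2-(trimethylsilyl)ethanol, C[Si](C)(C)CCO
Why: Addition–elimination at C4', a vinylogous acyl chloride activated by both carbonyl groups; the ether installed is base-stable and fluoride-labile.

Step 5
Reactants: 8 6-ethyl-5-methyl-2-oxo-4-[2-(trimethylsilyl)ethoxy]-2H-pyran-3-carbaldehyde
Product: 9 6-ethyl-3-(hydroxymethyl)-5-methyl-4-[2-(trimethylsilyl)ethoxy]-2H-pyran-2-one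
Conditions: NaBH4, CeCl3·7H2O, MeOH/THF, −40 °C
Reagents that add atoms: none
Why: Luche reduction gives 1,2-addition to the aldehyde and suppresses hydride addition–elimination at C4' and attack on the lactone.

Step 6
Reactants: 9 6-ethyl-3-(hydroxymethyl)-5-methyl-4-[2-(trimethylsilyl)ethoxy]-2H-pyran-2-one
Product: 10 3-(bromomethyl)-6-ethyl-5-methyl-4-[2-(trimethylsilyl)ethoxy]-2H-pyran-2-one
Conditions: CBr4, PPh3, CH2Cl2, 0 °C
Reagents that add atoms: carbon tetrabromide, BrC(Br)(Br)Br
Why: Appel bromination of a primary alcohol under neutral conditions that spare the silylethyl ether.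

Step 7
Reactants: 11 methyl (R)-oxirane-2-carboxylate
Product: 13 (R)-2-(oxiran-2-yl)propan-2-ol, via methyl ketone 12 (not isolated)
Conditions: MeMgCl (2.2 equiv), THF, −78 → −20 °C; aq. NH4Cl
Reagents that add atoms: methylmagnesium chloride, C[Mg]Cl
Why: Double Grignard addition to the ester is faster than epoxide opening at low temperature, and the chloride reagent limits halohydrin formation; the stereocentre is not touched.

Step 8
Reactants: 13 (R)-2-(oxiran-2-yl)propan-2-ol
Product: 14 (R)-2-[2-(benzyloxy)propan-2-yl]oxirane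
Conditions: 2-benzyloxy-1-methylpyridinium triflate, MgO, PhCF3, 85 °C
Reagents that add atoms: 2-benzyloxy-1-methylpyridinium trifluoromethanesulfonate, C[n+]1ccccc1OCc1ccccc1.[O-]S(=O)(=O)C(F)(F)F
Why: Neutral benzyl transfer etherifies the tertiary alcohol without forming its alkoxide, so Payne rearrangement is avoided; benzyl is chosen because a silyl group here would migrate to the neighbouring alkoxide in step 10.

Step 9
Reactants: 14 (R)-2-[2-(benzyloxy)propan-2-yl]oxirane; 15 ethoxyacetylene
Product: 17 (R)-2-(benzyloxy)-6-ethoxy-2-methylhex-5-yn-3-ol, via lithium ethoxyacetylide 16 (not isolated)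
Conditions: 15, n-BuLi, THF, −78 °C; then 14, BF3·OEt2, −78 °C
Reagents that add atoms: none
Why: Yamaguchi alkynylation opens the epoxide at the unhindered CH2; the C–O bond at the stereocentre is not broken, so the (R) configuration is kept.

Step 10
Reactants: 17 (R)-2-(benzyloxy)-6-ethoxy-2-methylhex-5-yn-3-ol
Product: 19 benzyl (R)-3-[(E)-1,2-dichlorovinyloxy]-6-ethoxy-2-methylhex-5-yn-2-yl ether, via potassium alkoxide 18 (not isolated)
Conditions: KH, THF, 0 °C; then Cl2C=CHCl, −40 °C → rt
Reagents that add atoms: trichloroethylene, ClC=C(Cl)Cl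
Why: The alkoxide eliminates HCl from trichloroethylene and adds anti to the dichloroacetylene formed, the standard route to (E)-1,2-dichlorovinyl ethers; the benzyl ether cannot migrate.

Step 11
Reactants: 19 benzyl (R)-3-[(E)-1,2-dichlorovinyloxy]-6-ethoxy-2-methylhex-5-yn-2-yl ether
Product: 20 2-{(R)-3-(benzyloxy)-2-[(E)-1,2-dichlorovinyloxy]-3-methylbutyl}-3-ethoxycyclobut-2-en-1-one
Conditions: CH2=C=O (from acetone pyrolysis), MeCN, 0 °C → rt
Reagents that add atoms: ketene, C=C=O
Why: Ketene–ynol ether (2+2) cycloaddition: the β-carbon of the only ynol ether present attacks the ketene carbonyl carbon and gives the 2-alkyl-3-ethoxycyclobutenone; the dichlorovinyl ether is too electron-poor to react.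

Step 12
Reactants: 20 2-{(R)-3-(benzyloxy)-2-[(E)-1,2-dichlorovinyloxy]-3-methylbutyl}-3-ethoxycyclobut-2-en-1-one
Product: 21 2-{(R)-3-(benzyloxy)-2-[(E)-1,2-dichlorovinyloxy]-3-methylbutyl}-3-hydroxycyclobut-2-en-1-one
Conditions: 0.5 M HCl, THF, 0 °C → rt; extraction into aq. NaHCO3, re-acidification
Reagents that add atoms: water, O
Why: Acid hydrolysis of the vinylogous ester (addition–elimination of water at C3) gives the enolized cyclobutane-1,3-dione, a vinylogous acid that is purified by acid–base extraction; benzyl and dichlorovinyl ethers tolerate dilute acid.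

Step 13
Reactants: 21 2-{(R)-3-(benzyloxy)-2-[(E)-1,2-dichlorovinyloxy]-3-methylbutyl}-3-hydroxycyclobut-2-en-1-one; 10 3-(bromomethyl)-6-ethyl-5-methyl-4-[2-(trimethylsilyl)ethoxy]-2H-pyran-2-one
Product: 24 2-{(R)-3-(benzyloxy)-3-methyl-2-[3-(6-ethyl-5-methyl-2-oxo-4-[2-(trimethylsilyl)ethoxy]-2H-pyran-3-yl)prop-1-ynyloxy]butyl}-3-(triisopropylsilyloxy)cyclobut-2-en-1-one, via dilithio alkynyl ether enolate 22 (not isolated), via lithium enolate 23 (not isolated)
Conditions: n-BuLi (3.05 equiv), THF, −78 → −40 °C; 10, −78 → −20 °C; iPr3SiOTf, −78 °C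
Reagents that add atoms: triisopropylsilyl trifluoromethanesulfonate, CC(C)[Si](OS(=O)(=O)C(F)(F)F)(C(C)C)C(C)C
Why: The first equivalent of base makes the β-diketonate, which resists both addition and a second deprotonation (that would give a cyclobutadiene dianion); two more equivalents turn the dichlorovinyl ether into the lithium alkynyl ether by elimination and chlorine–lithium exchange. The acetylide, far more nucleophilic than the diketonate, displaces the allylic-type bromide of 10, and O-silylation of the symmetrical enolate regenerates the cyclobutenone.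

Step 14
Reactants: 24 2-{(R)-3-(benzyloxy)-3-methyl-2-[3-(6-ethyl-5-methyl-2-oxo-4-[2-(trimethylsilyl)ethoxy]-2H-pyran-3-yl)prop-1-ynyloxy]butyl}-3-(triisopropylsilyloxy)cyclobut-2-en-1-one
Product: 29 3-{[(R)-2-[2-(benzyloxy)propan-2-yl]-6-hydroxy-4-(triisopropylsilyloxy)-2,3-dihydrobenzofuran-7-yl]methyl}-6-ethyl-5-methyl-4-[2-(trimethylsilyl)ethoxy]-2H-pyran-2-one, via vinylketene 25 (not isolated), via bicyclic vinylcyclobutenone 26 (not isolated), via dienylketene 27 (not isolated), via cyclohexadienone 28 (not isolated)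
Conditions: hν (254 nm, quartz), degassed MeCN (0.003 M), 20 °C; then 60 °C in the dark
Reagents that add atoms: none
Why: Proposed new method: an intramolecular, ether-tethered Danheiser benzannulation, whose closest known relatives are the intermolecular annulation of cyclobutenones or photochemically generated vinylketenes with alkoxy- and siloxyalkynes and the intramolecular ketene–alkyne (2+2) cycloaddition. Light at 254 nm, absorbed mainly by the vinylogous silyl ester, drives four-electron electrocyclic opening of 24 to vinylketene 25. The nucleophilic β-carbon of the alkynyl ether attacks the ketene carbonyl carbon (C6–C7) and the oxygen-bearing alkyne carbon bonds to the ketene α-carbon (C3a–C7a); this (2+2) closure makes ring B as a five-membered ring fused to the new cyclobutenone in 26. Strain-assisted four-electron opening of 26 gives dienylketene 27, where ketene and siloxyvinyl group are held cis on the dihydrofuran double bond, and six-electron electrocyclization (C5–C6) closes ring A as dienone 28, which tautomerizes to phenol 29. No stereocentre is made: C2 comes unchanged from 11, and the quaternary centre of 26 is lost again on ring opening. The step needs regiocontrol in the (2+2) event, which alkyne polarity and the three-atom tether both enforce (the other orientation would need a six-membered ring and attack by the electron-poor alkyne carbon); it also needs chemoselectivity against ketene dimerization and retro-ene loss of ketene from the secondary alkynyl ether, secured by high dilution and by generating 25 at ambient temperature, with heat applied only after the alkynyl ether is consumed.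

Step 15
Reactants: 29 3-{[(R)-2-[2-(benzyloxy)propan-2-yl]-6-hydroxy-4-(triisopropylsilyloxy)-2,3-dihydrobenzofuran-7-yl]methyl}-6-ethyl-5-methyl-4-[2-(trimethylsilyl)ethoxy]-2H-pyran-2-one
Product: 30 3-{[(R)-2-[2-(benzyloxy)propan-2-yl]-4,6-dihydroxy-2,3-dihydrobenzofuran-7-yl]methyl}-6-ethyl-4-hydroxy-5-methyl-2H-pyran-2-one
Conditions: n-Bu4NF (3 equiv), THF, 0 °C → rt; AcOH
Reagents that add atoms: none
Why: Fluoride cleaves the aryl silyl ether and the 2-(trimethylsilyl)ethyl vinylogous ester (β-elimination with loss of ethene); the benzyl ether and the lactone are inert.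

Step 16
Reactants: 30 3-{[(R)-2-[2-(benzyloxy)propan-2-yl]-4,6-dihydroxy-2,3-dihydrobenzofuran-7-yl]methyl}-6-ethyl-4-hydroxy-5-methyl-2H-pyran-2-one; 31 isobutyryl chloride
Product: 32 3-{[(R)-2-[2-(benzyloxy)propan-2-yl]-4,6-dihydroxy-5-isobutyryl-2,3-dihydrobenzofuran-7-yl]methyl}-6-ethyl-4-hydroxy-5-methyl-2H-pyran-2-one
Conditions: 31, TiCl4, CH2Cl2, −40 → 0 °C; aq. NaHCO3/MeOH work-up
Reagents that add atoms: none
Why: Friedel–Crafts acylation through the titanium phenoxide (O-acylation and Fries shift) at C5, the only unsubstituted carbon of ring A and ortho, ortho and para to three oxygens; the pyrone has no free carbon, and the basic work-up cleaves labile O-acyl groups.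

Step 17
Reactants: 32 3-{[(R)-2-[2-(benzyloxy)propan-2-yl]-4,6-dihydroxy-5-isobutyryl-2,3-dihydrobenzofuran-7-yl]methyl}-6-ethyl-4-hydroxy-5-methyl-2H-pyran-2-one
Product: 33 3-{[(R)-4,6-dihydroxy-2-(2-hydroxypropan-2-yl)-5-isobutyryl-2,3-dihydrobenzofuran-7-yl]methyl}-6-ethyl-4-hydroxy-5-methyl-2H-pyran-2-one
Conditions: H2 (1 atm), Pd(OH)2/C, EtOAc, rt
Reagents that add atoms: none
Why: Hydrogenolysis of the benzyl ether under neutral conditions frees the tertiary carbinol without acid and before any alkene is present; the chelated aryl ketone and the hydroxypyrone are reduced far more slowly.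

Step 18
Reactants: 33 3-{[(R)-4,6-dihydroxy-2-(2-hydroxypropan-2-yl)-5-isobutyryl-2,3-dihydrobenzofuran-7-yl]methyl}-6-ethyl-4-hydroxy-5-methyl-2H-pyran-2-one
Product: 34 4,6-di-O-acetyl-4'-O-acetyl derivative of 33 (tertiary hydroxyl free)
Conditions: Ac2O, pyridine, DMAP (cat.), 0 °C
Reagents that add atoms: acetic anhydride, CC(=O)OC(C)=O
Why: Acetylation caps the two phenols and the pyrone enol, which would consume the dehydrating reagent; the hindered tertiary alcohol is not acylated at 0 °C.

Step 19
Reactants: 34 4,6-di-O-acetyl-4'-O-acetyl derivative of 33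
Product: 35 4,6-di-O-acetyl-4'-O-acetyl derivative of 36
Conditions: Burgess reagent (MeO2C–N−–SO2–N+Et3), toluene, 50 °C
Reagents that add atoms: none
Why: Burgess dehydration by syn-elimination of the sulfamate ester; six methyl hydrogens compete with one hindered C2–H whose loss would give an enol ether, so the isopropenyl group should be the main product, as in related hydroxyisopropyl dihydrobenzofurans. C2 is not involved.

Step 20
Reactants: 35 4,6-di-O-acetyl-4'-O-acetyl derivative of 36
Product: 36 3-{[(R)-4,6-dihydroxy-5-isobutyryl-2-(prop-1-en-2-yl)-2,3-dihydrobenzofuran-7-yl]methyl}-6-ethyl-4-hydroxy-5-methyl-2H-pyran-2-one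
Conditions: K2CO3, MeOH, 0 °C; aq. NH4Cl
Reagents that add atoms: none
Why: Base-catalysed methanolysis of aryl and enol acetates is fast at 0 °C and leaves the allylic aryl ether, ketone and lactone intact.

## Compound list

1 | methyl 3-oxopentanoate | CCC(=O)CC(=O)OC | starting material
2 | N-methoxy-N-methylpropanamide | CCC(=O)N(C)OC | starting material
3 | dilithium 2,4-dianion of 1 (formed in situ) | COC(=O)C=C(O[Li])C(C)[Li] | intermediate
4 | methyl 4-methyl-3,5-dioxoheptanoate | CCC(=O)C(C)C(=O)CC(=O)OC | intermediate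
5 | 6-ethyl-4-hydroxy-5-methyl-2H-pyran-2-one | CCc1oc(=O)cc(O)c1C | intermediate
6 | [(4-chloro-6-ethyl-5-methyl-2-oxo-2H-pyran-3-yl)methylidene]dimethyliminium chloride (formed in situ) | CCc1oc(=O)c(C=[N+](C)C)c(Cl)c1C.[Cl-] | intermediate
7 | 4-chloro-6-ethyl-5-methyl-2-oxo-2H-pyran-3-carbaldehyde | CCc1oc(=O)c(C=O)c(Cl)c1C | intermediate
8 | 6-ethyl-5-methyl-2-oxo-4-[2-(trimethylsilyl)ethoxy]-2H-pyran-3-carbaldehyde | CCc1oc(=O)c(C=O)c(OCC[Si](C)(C)C)c1C | intermediate
9 | 6-ethyl-3-(hydroxymethyl)-5-methyl-4-[2-(trimethylsilyl)ethoxy]-2H-pyran-2-one | CCc1oc(=O)c(CO)c(OCC[Si](C)(C)C)c1C | intermediate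
10 | 3-(bromomethyl)-6-ethyl-5-methyl-4-[2-(trimethylsilyl)ethoxy]-2H-pyran-2-one | CCc1oc(=O)c(CBr)c(OCC[Si](C)(C)C)c1C | intermediate
11 | methyl (R)-oxirane-2-carboxylate (methyl (R)-glycidate) | COC(=O)[C@H]1CO1 | starting material
12 | (R)-1-(oxiran-2-yl)ethan-1-one (formed in situ) | CC(=O)[C@H]1CO1 | intermediate
13 | (R)-2-(oxiran-2-yl)propan-2-ol | CC(C)(O)[C@H]1CO1 | intermediate
14 | (R)-2-[2-(benzyloxy)propan-2-yl]oxirane | CC(C)(OCc1ccccc1)[C@H]1CO1 | intermediate
15 | ethoxyacetylene | CCOC#C | starting material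
16 | lithium ethoxyacetylide (formed in situ) | CCOC#C[Li] | intermediate
17 | (R)-2-(benzyloxy)-6-ethoxy-2-methylhex-5-yn-3-ol | CCOC#CC[C@@H](O)C(C)(C)OCc1ccccc1 | intermediate
18 | potassium alkoxide of 17 (formed in situ) | CCOC#CC[C@@H](O[K])C(C)(C)OCc1ccccc1 | intermediate
19 | benzyl (R)-3-[(E)-1,2-dichlorovinyloxy]-6-ethoxy-2-methylhex-5-yn-2-yl ether | CCOC#CC[C@@H](O/C(Cl)=C\Cl)C(C)(C)OCc1ccccc1 | intermediate
20 | 2-{(R)-3-(benzyloxy)-2-[(E)-1,2-dichlorovinyloxy]-3-methylbutyl}-3-ethoxycyclobut-2-en-1-one | O=C1CC(OCC)=C1C[C@@H](O/C(Cl)=C\Cl)C(C)(C)OCc1ccccc1 | intermediate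
21 | 2-{(R)-3-(benzyloxy)-2-[(E)-1,2-dichlorovinyloxy]-3-methylbutyl}-3-hydroxycyclobut-2-en-1-one | O=C1CC(O)=C1C[C@@H](O/C(Cl)=C\Cl)C(C)(C)OCc1ccccc1 | intermediate
22 | dilithio species: lithium enolate of the dione bearing the lithium alkynyl ether (formed in situ) | O=C1CC(O[Li])=C1C[C@@H](OC#C[Li])C(C)(C)OCc1ccccc1 | intermediate
23 | lithium enolate of the C-alkylated alkynyl ether (formed in situ) | O=C1CC(O[Li])=C1C[C@@H](OC#CCc2c(OCC[Si](C)(C)C)c(C)c(CC)oc2=O)C(C)(C)OCc1ccccc1 | intermediate
24 | 2-{(R)-3-(benzyloxy)-3-methyl-2-[3-(6-ethyl-5-methyl-2-oxo-4-[2-(trimethylsilyl)ethoxy]-2H-pyran-3-yl)prop-1-ynyloxy]butyl}-3-(triisopropylsilyloxy)cyclobut-2-en-1-one | O=C1CC(O[Si](C(C)C)(C(C)C)C(C)C)=C1C[C@@H](OC#CCc2c(OCC[Si](C)(C)C)c(C)c(CC)oc2=O)C(C)(C)OCc1ccccc1 | intermediate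
25 | vinylketene from ring opening of 24 (formed in situ) | O=C=C(C[C@@H](OC#CCc1c(OCC[Si](C)(C)C)c(C)c(CC)oc1=O)C(C)(C)OCc1ccccc1)C(=C)O[Si](C(C)C)(C(C)C)C(C)C | intermediate
26 | 2-oxabicyclo[3.2.0]hept-1(7)-en-6-one with 5-(1-silyloxyvinyl) and 7-pyronylmethyl groups, configured (R) at C3, mixture at C5 (formed in situ) | O=C1C(Cc3c(OCC[Si](C)(C)C)c(C)c(CC)oc3=O)=C2O[C@@H](C(C)(C)OCc3ccccc3)CC12C(=C)O[Si](C(C)C)(C(C)C)C(C)C | intermediate
27 | dienylketene from ring opening of 26 (formed in situ) | O=C=C(Cc1c(OCC[Si](C)(C)C)c(C)c(CC)oc1=O)C2=C(C(=C)O[Si](C(C)C)(C(C)C)C(C)C)C[C@H](C(C)(C)OCc1ccccc1)O2 | intermediate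
28 | cyclohexa-2,4-dienone tautomer of 29 (formed in situ) | O=C1CC(O[Si](C(C)C)(C(C)C)C(C)C)=C2C[C@H](C(C)(C)OCc3ccccc3)OC2=C1Cc3c(OCC[Si](C)(C)C)c(C)c(CC)oc3=O | intermediate
29 | 3-{[(R)-2-[2-(benzyloxy)propan-2-yl]-6-hydroxy-4-(triisopropylsilyloxy)-2,3-dihydrobenzofuran-7-yl]methyl}-6-ethyl-5-methyl-4-[2-(trimethylsilyl)ethoxy]-2H-pyran-2-one | CC(C)(OCc1ccccc1)[C@H]1Cc2c(O[Si](C(C)C)(C(C)C)C(C)C)cc(O)c(Cc3c(OCC[Si](C)(C)C)c(C)c(CC)oc3=O)c2O1 | intermediate
30 | 3-{[(R)-2-[2-(benzyloxy)propan-2-yl]-4,6-dihydroxy-2,3-dihydrobenzofuran-7-yl]methyl}-6-ethyl-4-hydroxy-5-methyl-2H-pyran-2-one | CC(C)(OCc1ccccc1)[C@H]1Cc2c(O)cc(O)c(Cc3c(O)c(C)c(CC)oc3=O)c2O1 | intermediate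
31 | isobutyryl chloride | CC(C)C(=O)Cl | starting material
32 | 3-{[(R)-2-[2-(benzyloxy)propan-2-yl]-4,6-dihydroxy-5-isobutyryl-2,3-dihydrobenzofuran-7-yl]methyl}-6-ethyl-4-hydroxy-5-methyl-2H-pyran-2-one | CC(C)(OCc1ccccc1)[C@H]1Cc2c(O)c(C(=O)C(C)C)c(O)c(Cc3c(O)c(C)c(CC)oc3=O)c2O1 | intermediate
33 | 3-{[(R)-4,6-dihydroxy-2-(2-hydroxypropan-2-yl)-5-isobutyryl-2,3-dihydrobenzofuran-7-yl]methyl}-6-ethyl-4-hydroxy-5-methyl-2H-pyran-2-one | CC(C)(O)[C@H]1Cc2c(O)c(C(=O)C(C)C)c(O)c(Cc3c(O)c(C)c(CC)oc3=O)c2O1 | intermediate
34 | triacetate of 33 (acetates at C4–O, C6–O and pyrone C4'–O; tertiary OH free) | CC(C)(O)[C@H]1Cc2c(OC(C)=O)c(C(=O)C(C)C)c(OC(C)=O)c(Cc3c(OC(C)=O)c(C)c(CC)oc3=O)c2O1 | intermediate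
35 | triacetate of 36 | C=C(C)[C@H]1Cc2c(OC(C)=O)c(C(=O)C(C)C)c(OC(C)=O)c(Cc3c(OC(C)=O)c(C)c(CC)oc3=O)c2O1 | intermediate
36 | 3-{[(R)-4,6-dihydroxy-5-isobutyryl-2-(prop-1-en-2-yl)-2,3-dihydrobenzofuran-7-yl]methyl}-6-ethyl-4-hydroxy-5-methyl-2H-pyran-2-one (CNP0206652.1) | C=C(C)[C@H]1Cc2c(O)c(C(=O)C(C)C)c(O)c(Cc3c(O)c(C)c(CC)oc3=O)c2O1 | target

## Step count and risks

Total: 20 steps. Longest linear sequence: 14 steps (11 → 36 through steps 7–20; the pyrone branch from 1 through steps 1–6 and 13–20 is equally long).

**Step 14 (key step, proposed new method).**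
- What may go wrong: the vinylketene may be lost to dimerization before it reaches the alkyne. The pyrone or the product phenol may decompose under the lamp. The alkynyl ether may fragment by the retro-ene path if the solution warms. The strained intermediate 26 may fail to open towards 27.
- Fallback (known chemistry, sets out from 31 and 5, returns at 33): Friedel–Crafts acylation of phloroglucinol with 31 gives 1-(2,4,6-trihydroxyphenyl)-2-methylpropan-1-one F1. C-prenylation with prenyl bromide in aqueous base gives the 3-prenyl compound F2, and silylation with t-BuMe2SiOTf its tris-silyl ether F3. Shi epoxidation, with the ketone enantiomer that delivers the (S)-epoxide, gives F4. Fluoride then removes the silyl groups, and the phenoxide para to the ketone opens the epoxide 5-exo with inversion to the (R)-dihydrobenzofuran triol F5. Mannich-type coupling of F5 with 5 and Eschenmoser's salt at the one free ring position gives 33.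

**Step 13.**
- What may go wrong: the alkynyllithium or residual n-BuLi may add to the lactone carbonyl of 10 instead of displacing bromide. The enolate may be alkylated or incompletely silylated.
- Fallback (sets out from 21, returns at 30, and makes steps 3–6 unnecessary): the same dianion 22 is quenched with paraformaldehyde and silylated twice to give the bis-silyl compound F6. Irradiation as in step 14 gives phenol F7, and n-Bu4NF the ortho-hydroxybenzyl alcohol F8. Heating F8 with unprotected pyrone 5 in toluene lets C3' of 5 add to the ortho-quinone methide and gives 30.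

**Step 12.**
- What may go wrong: water may open the four-membered 1,3-dione by retro-Claisen cleavage, and the dichlorovinyl ether may hydrolyse slowly in acid.
- Fallback (sets out from 14, returns at 21): epoxide 14 is opened with lithium tert-butoxyacetylide and BF3·OEt2 to give alcohol F9. KH and trichloroethylene give dichlorovinyl ether F10, and ketene the 3-tert-butoxycyclobutenone F11. Catalytic CF3CO2H in CH2Cl2 at 0 °C then releases isobutene and gives 21 without water.

**Step 16.**
- What may go wrong: TiCl4 may attack the tertiary benzyl ether, with ionization at the tertiary carbon and ring expansion of ring B to a chroman. The methylene bridge may be cleaved, or acyl migration from oxygen to C5 may be incomplete.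
- Fallback (sets out from 30, returns at 32): ortho-formylation with MgCl2, Et3N and paraformaldehyde in MeCN gives aldehyde F12. Excess i-PrMgCl adds to the aldehyde of the magnesium phenoxide to give carbinol F13. MnO2 oxidizes the benzylic alcohol to ketone 32.

Further compounds
F1 | step 14 | 1-(2,4,6-trihydroxyphenyl)-2-methylpropan-1-one | CC(C)C(=O)c1c(O)cc(O)cc1O
F2 | step 14 | 1-[2,4,6-trihydroxy-3-(3-methylbut-2-en-1-yl)phenyl]-2-methylpropan-1-one | CC(C)C(=O)c1c(O)cc(O)c(CC=C(C)C)c1O
F3 | step 14 | tris(tert-butyldimethylsilyl) ether of F2 | CC(C)C(=O)c1c(O[Si](C)(C)C(C)(C)C)cc(O[Si](C)(C)C(C)(C)C)c(CC=C(C)C)c1O[Si](C)(C)C(C)(C)C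
F4 | step 14 | (S)-epoxide of F3 | CC(C)C(=O)c1c(O[Si](C)(C)C(C)(C)C)cc(O[Si](C)(C)C(C)(C)C)c(C[C@@H]2OC2(C)C)c1O[Si](C)(C)C(C)(C)C
F5 | step 14 | 1-[(R)-4,6-dihydroxy-2-(2-hydroxypropan-2-yl)-2,3-dihydrobenzofuran-5-yl]-2-methylpropan-1-one | CC(C)(O)[C@H]1Cc2c(O)c(C(=O)C(C)C)c(O)cc2O1
F6 | step 13 | 2-{(R)-3-(benzyloxy)-3-methyl-2-[3-(triisopropylsilyloxy)prop-1-ynyloxy]butyl}-3-(triisopropylsilyloxy)cyclobut-2-en-1-one | O=C1CC(O[Si](C(C)C)(C(C)C)C(C)C)=C1C[C@@H](OC#CCO[Si](C(C)C)(C(C)C)C(C)C)C(C)(C)OCc1ccccc1
F7 | step 13 | (R)-2-[2-(benzyloxy)propan-2-yl]-4-(triisopropylsilyloxy)-7-[(triisopropylsilyloxy)methyl]-2,3-dihydrobenzofuran-6-ol | CC(C)(OCc1ccccc1)[C@H]1Cc2c(O[Si](C(C)C)(C(C)C)C(C)C)cc(O)c(CO[Si](C(C)C)(C(C)C)C(C)C)c2O1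
F8 | step 13 | (R)-2-[2-(benzyloxy)propan-2-yl]-7-(hydroxymethyl)-2,3-dihydrobenzofuran-4,6-diol | CC(C)(OCc1ccccc1)[C@H]1Cc2c(O)cc(O)c(CO)c2O1
F9 | step 12 | (R)-2-(benzyloxy)-6-(tert-butoxy)-2-methylhex-5-yn-3-ol | CC(C)(C)OC#CC[C@@H](O)C(C)(C)OCc1ccccc1
F10 | step 12 | benzyl (R)-6-(tert-butoxy)-3-[(E)-1,2-dichlorovinyloxy]-2-methylhex-5-yn-2-yl ether | CC(C)(C)OC#CC[C@@H](O/C(Cl)=C\Cl)C(C)(C)OCc1ccccc1
F11 | step 12 | 2-{(R)-3-(benzyloxy)-2-[(E)-1,2-dichlorovinyloxy]-3-methylbutyl}-3-(tert-butoxy)cyclobut-2-en-1-one | O=C1CC(OC(C)(C)C)=C1C[C@@H](O/C(Cl)=C\Cl)C(C)(C)OCc1ccccc1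
F12 | step 16 | (R)-2-[2-(benzyloxy)propan-2-yl]-7-[(6-ethyl-4-hydroxy-5-methyl-2-oxo-2H-pyran-3-yl)methyl]-4,6-dihydroxy-2,3-dihydrobenzofuran-5-carbaldehyde | CC(C)(OCc1ccccc1)[C@H]1Cc2c(O)c(C=O)c(O)c(Cc3c(O)c(C)c(CC)oc3=O)c2O1
F13 | step 16 | 3-{[(R)-2-[2-(benzyloxy)propan-2-yl]-4,6-dihydroxy-5-(1-hydroxy-2-methylpropyl)-2,3-dihydrobenzofuran-7-yl]methyl}-6-ethyl-4-hydroxy-5-methyl-2H-pyran-2-one (carbinol epimers) | CC(C)(OCc1ccccc1)[C@H]1Cc2c(O)c(C(O)C(C)C)c(O)c(Cc3c(O)c(C)c(CC)oc3=O)c2O1
A1 | alternative 1 | 1-[4-hydroxy-3-iodo-2,6-bis(methoxymethoxy)phenyl]-2-methylpropan-1-one | CC(C)C(=O)c1c(OCOC)cc(O)c(I)c1OCOC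
A2 | alternative 1 | isoprene | C=CC(C)=C
A3 | alternative 1 | (R)-1-[4,6-bis(methoxymethoxy)-2-isopropenyl-2,3-dihydrobenzofuran-5-yl]-2-methylpropan-1-one | C=C(C)[C@H]1Cc2c(OCOC)c(C(=O)C(C)C)c(OCOC)cc2O1
A4 | alternative 2 | 6-ethyl-2,2,5-trimethyl-4H-1,3-dioxin-4-one | CCC1=C(C)C(=O)OC(C)(C)O1
A5 | alternative 2 | tert-butyldimethylsilyl ketene acetal of the C6–O/C7 dihydrocoumarin of the 4-O-methoxymethyl core | C=C(C)[C@H]1Cc2c(OCOC)c(C(=O)C(C)C)c3OC(O[Si](C)(C)C(C)(C)C)=CCc3c2O1
A6 | alternative 2 | 4-O-methoxymethyl ether of 36 | C=C(C)[C@H]1Cc2c(OCOC)c(C(=O)C(C)C)c(O)c(Cc3c(O)c(C)c(CC)oc3=O)c2O1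
A7 | alternative 3 | tosylhydrazone of 2,4-bis(tert-butyldimethylsilyloxy)-3-isobutyryl-6-[2-methyl-2-(triethylsilyloxy)propoxy]benzaldehyde | CC(C)(O[Si](CC)(CC)CC)COc1cc(O[Si](C)(C)C(C)(C)C)c(C(=O)C(C)C)c(O[Si](C)(C)C(C)(C)C)c1C=NNS(=O)(=O)c1ccc(C)cc1
A8 | alternative 3 | (R)-1-{4,6-bis(tert-butyldimethylsilyloxy)-2-[2-(triethylsilyloxy)propan-2-yl]-2,3-dihydrobenzofuran-5-yl}-2-methylpropan-1-one | CC(C)(O[Si](CC)(CC)CC)[C@H]1Cc2c(O[Si](C)(C)C(C)(C)C)c(C(=O)C(C)C)c(O[Si](C)(C)C(C)(C)C)cc2O1
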